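Left-handed product in Wednesday's run appears after a lag, then climbs from 2.4 % at 3.00 h to 9.1 % at 8.00 h.

| flask | left-handed substrate | right-handed substrate | partner | precatalyst | temperature | remark | time |
|---|---|---|---|---|---|---|---|
| Friday's | 0.20 M | 0.20 M | 0.15 M | 13 mM | 35 °C | run made earlier |  |
| Wednesday's | 0.20 M | 0.20 M | 0.60 M | 13 mM | 70 °C | run made earlier |  |
| Thursday's | 0.20 M | 0.20 M | 0.30 M | 20 mM | 35 °C | run made earlier |  |
| ochre | 0.20 M | 0.20 M | 0.300 M | 13 mM | 70 °C |  | 12 h |
| green | 0.20 M | 0.20 M | 0.300 M | 13 mM | 100 °C |  | 12 h |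
| red | 0.20 M | 0.20 M | 0.300 M | 13 mM | 40 °C |  | 12 h |

| run | time / h | left-handed product / % |
|---|---|---|
| Friday's | 5.00 | 0 |
| Friday's | 8.00 | 1.0 |
| Friday's | 12.0 | 0.5 |
| Friday's | 25.0 | 0.2 |
| Friday's | 30.0 | 0.9 |
| Friday's | 60.0 | 0 |
| Wednesday's | 0.667 | 0 |
| Wednesday's | 2.00 | 0.8 |
| Wednesday's | 3.00 | 2.4 |
| Wednesday's | 5.00 | 5.8 |
| Wednesday's | 8.00 | 9.1 |
| Wednesday's | 10.0 | 9.6 |
| Thursday's | 5.00 | 0 |
| Thursday's | 15.0 | 0.7 |
| Thursday's | 25.0 | 0 |
| Thursday's | 30.0 | 1.3 |
| Thursday's | 60.0 | 1.7 |

(each reading ± 1 percentage point)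

- free catalyst is single-handed; left-handed substrate and right-handed substrate are mirror images of each other, charged as a racemate, each of them at the stated concentration

- which flask leads in amount of left-handed product, in percent of the left-handed substrate and right-handed substrate together charged ("all alike" within 1.5 percentage points) (ochre / green / red / all alike)
- how much left-handed product is there at the end, in percent of the left-handed substrate and right-handed substrate together charged: ochre
- how much left-handed product is there at the end, in percent of the left-handed substrate and right-handed substrate together charged: green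
- how much left-handed product is there at the end, in percent of the left-handed substrate and right-handed substrate together charged: red

Take the rate as first order in partner. The specific rate s is then the slope of left-handed product, as a fraction of both substrates charged, divided by the partner concentration. Wednesday's readings give 0.0223 M⁻¹ h⁻¹. That slope, run back to zero, leaves a lag of 1.21 h. Taking the lag as inverse to s times partner, ochre's lag is 2.42 h, so ochre reaches 6.42 %.

Thursday's last reading, scaled to 13 mM of precatalyst, gives 6.14 × 10⁻⁴ M⁻¹ h⁻¹ at 35 °C, far below the value at 70 °C. The two values give an activation energy E of 90.3 kJ mol⁻¹.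

At 100 °C, s becomes 0.284 M⁻¹ h⁻¹. A straight line in green then reaches 102 %, above the ceiling of 50.0 %. The single-handed catalyst is taken to turn over the left-handed substrate, which is then the limiting reagent. Partner is consumed along with that substrate, so green's rate is taken as second order, in both of them, with one partner used per product, and green reaches 37.3 %.

Red's slope gives 0.388 %, a high figure, since its scaled lag of 50.1 h is longer than 12 h.

The weak link is the cold reading, with its scatter of 1 percentage point. One standard deviation upward lowers E to 78.7 kJ mol⁻¹ and s at 100 °C to 0.205 M⁻¹ h⁻¹, and green still reaches 32.8 %, more than ochre.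

The forecast names ochre as leader, with 5 %, 3 % and 0.2 % for ochre, green and red: “Green activates fast but probably dies faster still”.

The leader is green, with 24.4 % against 5.18 % in ochre and 0.0304 % in red. Green also holds 17.9 % of right-handed product, so its two products together come to 42.3 %, beside the reckoned 37.3 %.

    free catalyst + left-handed substrate ⇌ catalyst intermediate A (K = 11.0 M⁻¹, k = 0.200 M⁻¹ s⁻¹, Ea = 45.0 kJ mol⁻¹, ΔH = 38.0 kJ mol⁻¹)
    free catalyst + right-handed substrate ⇌ catalyst intermediate B (K = 1.60 M⁻¹, k = 0.490 M⁻¹ s⁻¹, Ea = 70.0 kJ mol⁻¹, ΔH = −19.0 kJ mol⁻¹)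
    partner + catalyst intermediate A → free catalyst + left-handed product (k = 0.00410 M⁻¹ s⁻¹, Ea = 74.0 kJ mol⁻¹)
    partner + catalyst intermediate B → free catalyst + right-handed product (k = 2.30 × 10⁻⁴ M⁻¹ s⁻¹, Ea = 95.0 kJ mol⁻¹)
    left-handed product ⇌ right-handed product (k = 4.10 × 10⁻⁵ s⁻¹, Ea = 119 kJ mol⁻¹)
    partner + precatalyst → free catalyst + spent reagent (k = 0.00690 M⁻¹ s⁻¹, Ea = 87.0 kJ mol⁻¹)
    (constants at 100 °C)

For a repeat of red at 65 °C, s becomes 0.0140 M⁻¹ h⁻¹ and gives 3.42 %. That flask holds 2.90 %.

The numbers in the tables are simulated for an exercise.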